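Numbering follows the C15 chain: C1≡C2–C3=C4–C5–C6(O)–C7(Cl)–C8–C9(Cl)–C10(OAc)–C11–C12(O)–C13(Br)–C14–C15. The ring is the oxocane O/C6–C12 with the C6 and C12 arms trans; configuration 6S,7S,9S,10S,12R,13S.
Enabling feature: C9 lies 1,5-transannular to the ring oxygen, so the oxocane is the perimeter of two five-membered rings (O/C6/C7/C8/C9 and O/C9/C10/C11/C12) that share an O–C9 bond. C13–Br is vicinal to O–C12, and C9–Cl is trans-vicinal to C10–OAc.
Retrosynthetic cuts, in order: C2–C3 and C3–I. Then O–C12, C13–Br and C9–Cl together (O–C9 restored), which leads back to an all-cis 2,3,5-trisubstituted tetrahydrofuran with an (E)-hexenyl acetate arm. Then C7–Cl, O–C6, C7–C8 (aldol) and C10–C11 (alkylation).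
Forward: a C8–C15 methyl ketone and a C3–C7 α-chloroaldehyde are joined by aldol. A temporary C6/C7 epoxide is opened to the tetrahydrofuran O/C6–C9. Br+ then closes O–C12 to a bicyclic oxonium, whose O–C9 bond is cut by the C10 acetate and then chloride, leaving the oxocane as the last ring.
Stereochemistry: C10 comes from an Evans auxiliary and C6 from organocatalytic α-chlorination (net retention by double inversion). C7 comes from a Cornforth-controlled aldol followed by SN2 inversion to chloride, and C9–O from 1,3-syn reduction. C12/C13 come from anti addition to the E-alkene on the convex face, and C9–Cl from double inversion.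

Key step: step 14

Assumption: (2R,5R)-2,5-diphenylpyrrolidine is taken to deliver the (S)-chloride in step 6. If the sense of induction is the reverse, the (2S,5S) antipode is used and nothing else changes.

Step 1
Reactants: 1 (R)-4-benzyloxazolidin-2-one; 2 (4-methoxyphenoxy)acetic acid
Product: 4 (R)-4-benzyl-3-[(4-methoxyphenoxy)acetyl]oxazolidin-2-one, via mixed pivalic anhydride 3 (not isolated)
Conditions: PivCl, Et3N, THF, −20 °C; then LiCl, 1, −20 °C → rt
Reagents that add atoms: none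
Why: Mixed-anhydride N-acylation of an Evans oxazolidinone takes place at the less hindered aryloxyacetyl carbonyl and creates no stereocentre.

Step 2
Reactants: 4 (R)-4-benzyl-3-[(4-methoxyphenoxy)acetyl]oxazolidin-2-one; 5 (E)-1-bromopent-2-ene
Product: 7 (R)-4-benzyl-3-[(2S,4E)-2-(4-methoxyphenoxy)hept-4-enoyl]oxazolidin-2-one, via sodium (Z)-enolate 6 (not isolated)
Conditions: NaHMDS, THF, −78 °C; then 5, Bu4NI (cat.), −78 → −45 °C
Reagents that add atoms: none
Why: Evans-type glycolate alkylation, in which the chelated (Z)-enolate is attacked by the primary allylic bromide (SN2, E geometry kept) on the face opposite the benzyl group, setting C10 as S.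

Step 3
Reactants: 7 (R)-4-benzyl-3-[(2S,4E)-2-(4-methoxyphenoxy)hept-4-enoyl]oxazolidin-2-one
Product: 8 (2S,4E)-N-methoxy-2-(4-methoxyphenoxy)-N-methylhept-4-enamide
Conditions: MeNH(OMe)·HCl, AlMe3, CH2Cl2, 0 °C → rt
Reagents that add atoms: N,O-dimethylhydroxylamine hydrochloride, CNOC.Cl
Why: Aluminium-amide transamidation (Weinreb amide synthesis) attacks the exocyclic carbonyl, which the α-aryloxy group activates, releases the auxiliary and leaves C10 untouched.

Step 4
Reactants: 8 (2S,4E)-N-methoxy-2-(4-methoxyphenoxy)-N-methylhept-4-enamide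
Product: 9 (3S,5E)-3-(4-methoxyphenoxy)oct-5-en-2-one
Conditions: MeMgBr, THF, 0 °C; aq. work-up
Reagents that add atoms: methylmagnesium bromide, C[Mg]Br
Why: In the Weinreb ketone synthesis, chelation prevents over-addition, so the methyl ketone (C8–C15) should form without epimerisation at C10.

Step 5
Reactants: 10 5-(trimethylsilyl)pent-4-yn-1-ol
Product: 11 5-(trimethylsilyl)pent-4-ynal
Conditions: TEMPO (cat.), PhI(OAc)2, CH2Cl2, rt
Reagents that add atoms: none
Why: The oxoammonium (TEMPO) oxidation of a primary alcohol stops at the aldehyde and tolerates the silyl alkyne.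

Step 6
Reactants: 11 5-(trimethylsilyl)pent-4-ynal
Product: 12 (S)-2-chloro-5-(trimethylsilyl)pent-4-ynal
Conditions: NCS, (2R,5R)-2,5-diphenylpyrrolidine (10 mol %), CH2Cl2, 0 °C → rt; used directly
Reagents that add atoms: N-chlorosuccinimide, O=C1CCC(=O)N1Cl
Why: Enamine-catalysed α-chlorination of an aldehyde, in which the C2-symmetric amine shields one enamine face and sets C6 as S; immediate use limits racemisation.

Step 7
Reactants: 9 (3S,5E)-3-(4-methoxyphenoxy)oct-5-en-2-one; 12 (S)-2-chloro-5-(trimethylsilyl)pent-4-ynal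
Product: 14 (4S,5R,8S,10E)-4-chloro-5-hydroxy-8-(4-methoxyphenoxy)-1-(trimethylsilyl)tridec-10-en-1-yn-7-one, via kinetic lithium enolate 13 (not isolated)
Conditions: LDA, THF, −78 °C; then 12, −78 °C; aq. NH4Cl
Reagents that add atoms: none
Why: Lithium-enolate aldol addition to an α-chloroaldehyde follows the Cornforth model and should give the 1,2-anti chlorohydrin, so the C6 chloride sets C7 as R while the C7–C8 bond joins the two fragments.

Step 8
Reactants: 14 (4S,5R,8S,10E)-4-chloro-5-hydroxy-8-(4-methoxyphenoxy)-1-(trimethylsilyl)tridec-10-en-1-yn-7-one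
Product: 15 (4S,5R,7S,8S,10E)-4-chloro-8-(4-methoxyphenoxy)-1-(trimethylsilyl)tridec-10-en-1-yne-5,7-diol
Conditions: Et2BOMe, NaBH4, THF/MeOH, −78 °C; AcOH, then MeOH co-evaporation
Reagents that add atoms: none
Why: The Narasaka–Prasad reduction delivers hydride to the boron-chelated β-hydroxy ketone to give the 1,3-syn diol (C9 = S), a sense reinforced by the polar Felkin–Anh preference of the α-aryloxy centre.

Step 9
Reactants: 15 (4S,5R,7S,8S,10E)-4-chloro-8-(4-methoxyphenoxy)-1-(trimethylsilyl)tridec-10-en-1-yne-5,7-diol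
Product: 16 (2S,3S,5E)-3-(4-methoxyphenoxy)-1-[(2R,3R)-3-(prop-2-ynyl)oxiran-2-yl]oct-5-en-2-ol
Conditions: K2CO3, MeOH, 0 °C → rt
Reagents that add atoms: none
Why: Intramolecular Williamson closure of the anti chlorohydrin (inversion at C6) gives the trans-epoxide, and the same basic methanol removes the alkynyl silyl group.

Step 10
Reactants: 16 (2S,3S,5E)-3-(4-methoxyphenoxy)-1-[(2R,3R)-3-(prop-2-ynyl)oxiran-2-yl]oct-5-en-2-ol
Product: 17 (2S,3R,5S)-5-[(1S,3E)-1-(4-methoxyphenoxy)hex-3-enyl]-2-(prop-2-ynyl)tetrahydrofuran-3-ol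
Conditions: BF3·OEt2 (cat.), CH2Cl2, −40 → 0 °C
Reagents that add atoms: none
Why: In this Lewis-acid-catalysed cyclisation of a trans-3,4-epoxy alcohol, the C9 hydroxyl opens the epoxide at C6 with inversion (formally 5-endo, the 4-exo oxetane path being strained) to give the 2,5-cis-2,3-trans ring, and the aryl ether oxygen is too weak a nucleophile to compete.

Step 11
Reactants: 17 (2S,3R,5S)-5-[(1S,3E)-1-(4-methoxyphenoxy)hex-3-enyl]-2-(prop-2-ynyl)tetrahydrofuran-3-ol
Product: 18 (2S,3S,5S)-3-chloro-5-[(1S,3E)-1-(4-methoxyphenoxy)hex-3-enyl]-2-(prop-2-ynyl)tetrahydrofuran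
Conditions: (n-Oct)3P, CCl4, toluene, 70 °C
Reagents that add atoms: carbon tetrachloride, ClC(Cl)(Cl)Cl
Why: Appel-type deoxychlorination proceeds by SN2 displacement of the alkoxyphosphonium group, inverting C7 (R to S) and giving the all-cis chloride.

Step 12
Reactants: 18 (2S,3S,5S)-3-chloro-5-[(1S,3E)-1-(4-methoxyphenoxy)hex-3-enyl]-2-(prop-2-ynyl)tetrahydrofuran
Product: 19 (1S,3E)-1-[(2S,4S,5S)-4-chloro-5-(prop-2-ynyl)tetrahydrofuran-2-yl]hex-3-en-1-ol
Conditions: (NH4)2Ce(NO3)6, MeCN/H2O, 0 °C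
Reagents that add atoms: none
Why: Oxidative cleavage of a 4-methoxyphenyl ether by cerium(IV) breaks the aryl–O bond, so C10 keeps its configuration and the alkene, alkyne and chloride are spared.

Step 13
Reactants: 19 (1S,3E)-1-[(2S,4S,5S)-4-chloro-5-(prop-2-ynyl)tetrahydrofuran-2-yl]hex-3-en-1-ol
Product: 20 (1S,3E)-1-[(2S,4S,5S)-4-chloro-5-(prop-2-ynyl)tetrahydrofuran-2-yl]hex-3-enyl acetate
Conditions: Ac2O, pyridine, DMAP (cat.), CH2Cl2, 0 °C → rt
Reagents that add atoms: acetic anhydride, CC(=O)OC(C)=O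
Why: DMAP-catalysed acetylation of the only hydroxyl installs the final C10 ester, which also serves as the relay group of the next step.

Step 14
Reactants: 20 (1S,3E)-1-[(2S,4S,5S)-4-chloro-5-(prop-2-ynyl)tetrahydrofuran-2-yl]hex-3-enyl acetate
Product: 23 (2R,4S,5S,7S,8S)-2-[(S)-1-bromopropyl]-5,7-dichloro-8-(prop-2-ynyl)oxocan-4-yl acetate, via bicyclic oxonium salt 21 (not isolated), via cis-fused acetoxonium salt 22 (not isolated)
Conditions: BDSB (Et2SBr·SbCl5Br), MeNO2, −25 °C, 10 min; then n-Bu4NCl (excess) in CH2Cl2, −25 °C → rt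
Reagents that add atoms: bromodiethylsulfonium bromopentachloroantimonate (BDSB), CC[S+](Br)CC.Cl[Sb-](Cl)(Cl)(Cl)(Cl)Br; tetrabutylammonium chloride, CCCC[N+](CCCC)(CCCC)CCCC.[Cl-]
Why: Proposed new method: BDSB transfers Br+ to the only alkene (C12=C13) and the tetrahydrofuran oxygen attacks C12 anti to bromine (5-exo, closing ring O/C9–C12) to give the 1-oxoniabicyclo[3.3.0]octane 21; the C10 acetate carbonyl then displaces the oxonium oxygen from the ring-fusion carbon C9 from the rear (5-exo-tet), cutting the shared O–C9 bond so that the oxocane arises as the perimeter of the two five-membered rings (ring expansion, not a direct eight-membered closure) in the form of the cis-fused 1,3-dioxolan-2-ylium 22, which added chloride opens at C9 with a second inversion. The closest known reaction types are the BDSB ring-expanding bromoetherification of tetrahydrofurans that carry a tethered tert-butyl carbonate and the halide opening of diol-derived acetoxonium ions to trans-halohydrin acetates; what is new is their merger, with an acetate as relay and external chloride as terminator. C13 (S) follows from anti addition to the E-alkene, C12 (R) from closure with the bromopropyl arm on the convex face of 21 (trans to the O–C6 bond and to C8), and C9 (S) from double inversion of the (9S) ether carbon, while C6, C7 and C10 are not touched. Site selectivity in 21 (C9, not C6 or C12) is secured by the tether, since the acetate reaches only C9 through a five-membered transition state, C6 and C12 are deactivated by the adjacent C–Cl and C–Br bonds, and chloride is added only after the relay has occupied the rear of C9. Regioselectivity in 22 (C9, not C10) should follow from the bromopropyl group at C12, which lies on the face from which chloride must approach and is 1,3-syn to the C10 trajectory, whereas C7 carries only hydrogen on that face. Chemoselectivity rests on the much lower reactivity of the terminal alkyne towards Br+, and on 5-exo capture by the sp3 ether oxygen outrunning 6-exo capture by the ester carbonyl, which low temperature and the halide-free first stage are meant to favour.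

Step 15
Reactants: 23 (2R,4S,5S,7S,8S)-2-[(S)-1-bromopropyl]-5,7-dichloro-8-(prop-2-ynyl)oxocan-4-yl acetate
Product: 25 (2R,4S,5S,7S,8S)-2-[(S)-1-bromopropyl]-5,7-dichloro-8-[(E)-3-iodoprop-2-enyl]oxocan-4-yl acetate, via (E)-alkenylzirconocene chloride 24 (not isolated)
Conditions: Cp2Zr(H)Cl, THF, 0 °C → rt; then I2, 0 °C
Reagents that add atoms: iodine, II
Why: Hydrozirconation with the Schwartz reagent adds syn with Zr at the terminal carbon, faster than it attacks the acetate, and iodinolysis with retention gives the (E)-vinyl iodide (C3=C4).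

Step 16
Reactants: 25 (2R,4S,5S,7S,8S)-2-[(S)-1-bromopropyl]-5,7-dichloro-8-[(E)-3-iodoprop-2-enyl]oxocan-4-yl acetate
Product: 26 (2R,4S,5S,7S,8S)-2-[(S)-1-bromopropyl]-5,7-dichloro-8-[(E)-pent-2-en-4-ynyl]oxocan-4-yl acetate (target)
Conditions: HC≡CMgBr, ZnBr2, THF, 0 °C; then 25, Pd(PPh3)4 (5 mol %), rt
Reagents that add atoms: ethynylzinc bromide (from ethynylmagnesium bromide and zinc bromide), C#C[Zn]Br
Why: Negishi coupling of an alkenyl iodide with an ethynylzinc halide retains the E geometry and gives the free terminal enyne directly, under conditions that spare the acetate and the secondary halides.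

Compound list
1 | (R)-4-benzyloxazolidin-2-one | O=C1N[C@H](Cc2ccccc2)CO1 | starting material
2 | (4-methoxyphenoxy)acetic acid | COc1ccc(OCC(=O)O)cc1 | starting material
3 | (4-methoxyphenoxy)acetic pivalic anhydride | COc1ccc(OCC(=O)OC(=O)C(C)(C)C)cc1 | intermediate
4 | (R)-4-benzyl-3-[(4-methoxyphenoxy)acetyl]oxazolidin-2-one | COc1ccc(OCC(=O)N2[C@H](Cc3ccccc3)COC2=O)cc1 | intermediate
5 | (E)-1-bromopent-2-ene | CC/C=C/CBr | starting material
6 | sodium (Z)-enolate of 4 | COc1ccc(O/C=C(\[O-])N2[C@H](Cc3ccccc3)COC2=O)cc1.[Na+] | intermediate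
7 | (R)-4-benzyl-3-[(2S,4E)-2-(4-methoxyphenoxy)hept-4-enoyl]oxazolidin-2-one | CC/C=C/C[C@H](Oc1ccc(OC)cc1)C(=O)N1[C@H](Cc2ccccc2)COC1=O | intermediate
8 | (2S,4E)-N-methoxy-2-(4-methoxyphenoxy)-N-methylhept-4-enamide | CC/C=C/C[C@H](Oc1ccc(OC)cc1)C(=O)N(C)OC | intermediate
9 | (3S,5E)-3-(4-methoxyphenoxy)oct-5-en-2-one | CC/C=C/C[C@H](Oc1ccc(OC)cc1)C(C)=O | intermediate
10 | 5-(trimethylsilyl)pent-4-yn-1-ol | C[Si](C)(C)C#CCCCO | starting material
11 | 5-(trimethylsilyl)pent-4-ynal | C[Si](C)(C)C#CCCC=O | intermediate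
12 | (S)-2-chloro-5-(trimethylsilyl)pent-4-ynal | C[Si](C)(C)C#CC[C@H](Cl)C=O | intermediate
13 | kinetic lithium enolate of 9 | CC/C=C/C[C@H](Oc1ccc(OC)cc1)C(=C)[O-].[Li+] | intermediate
14 | (4S,5R,8S,10E)-4-chloro-5-hydroxy-8-(4-methoxyphenoxy)-1-(trimethylsilyl)tridec-10-en-1-yn-7-one | CC/C=C/C[C@H](Oc1ccc(OC)cc1)C(=O)C[C@@H](O)[C@@H](Cl)CC#C[Si](C)(C)C | intermediate
15 | (4S,5R,7S,8S,10E)-4-chloro-8-(4-methoxyphenoxy)-1-(trimethylsilyl)tridec-10-en-1-yne-5,7-diol | CC/C=C/C[C@H](Oc1ccc(OC)cc1)[C@@H](O)C[C@@H](O)[C@@H](Cl)CC#C[Si](C)(C)C | intermediate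
16 | (2S,3S,5E)-3-(4-methoxyphenoxy)-1-[(2R,3R)-3-(prop-2-ynyl)oxiran-2-yl]oct-5-en-2-ol | CC/C=C/C[C@H](Oc1ccc(OC)cc1)[C@@H](O)C[C@H]1O[C@@H]1CC#C | intermediate
17 | (2S,3R,5S)-5-[(1S,3E)-1-(4-methoxyphenoxy)hex-3-enyl]-2-(prop-2-ynyl)tetrahydrofuran-3-ol | CC/C=C/C[C@H](Oc1ccc(OC)cc1)[C@@H]1C[C@@H](O)[C@H](CC#C)O1 | intermediate
18 | (2S,3S,5S)-3-chloro-5-[(1S,3E)-1-(4-methoxyphenoxy)hex-3-enyl]-2-(prop-2-ynyl)tetrahydrofuran | CC/C=C/C[C@H](Oc1ccc(OC)cc1)[C@@H]1C[C@H](Cl)[C@H](CC#C)O1 | intermediate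
19 | (1S,3E)-1-[(2S,4S,5S)-4-chloro-5-(prop-2-ynyl)tetrahydrofuran-2-yl]hex-3-en-1-ol | CC/C=C/C[C@H](O)[C@@H]1C[C@H](Cl)[C@H](CC#C)O1 | intermediate
20 | (1S,3E)-1-[(2S,4S,5S)-4-chloro-5-(prop-2-ynyl)tetrahydrofuran-2-yl]hex-3-enyl acetate | CC/C=C/C[C@H](OC(C)=O)[C@@H]1C[C@H](Cl)[C@H](CC#C)O1 | intermediate
21 | 1-oxoniabicyclo[3.3.0]octane salt (O+ bonded to C6, C9 and C12; bromopropyl exo; propargyl, C7–Cl and C10–OAc endo) | CC[C@H](Br)[C@H]1C[C@H](OC(C)=O)[C@@H]2C[C@H](Cl)[C@H](CC#C)[O+]12.Cl[Sb-](Cl)(Cl)(Cl)(Cl)Br | intermediate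
22 | 2-methyl-1,3-dioxolan-2-ylium salt cis-fused at C9/C10 of the oxocane | CC[C@H](Br)[C@H]1C[C@@H]2OC(C)=[O+][C@@H]2C[C@H](Cl)[C@H](CC#C)O1.Cl[Sb-](Cl)(Cl)(Cl)(Cl)Br | intermediate
23 | (2R,4S,5S,7S,8S)-2-[(S)-1-bromopropyl]-5,7-dichloro-8-(prop-2-ynyl)oxocan-4-yl acetate | C#CC[C@@H]1O[C@@H]([C@@H](Br)CC)C[C@H](OC(C)=O)[C@@H](Cl)C[C@@H]1Cl | intermediate
24 | (E)-alkenylzirconocene chloride derived from 23 (Cp rings drawn σ-bound) | Cl[Zr](C2C=CC=C2)(C3C=CC=C3)/C=C/C[C@@H]1O[C@@H]([C@@H](Br)CC)C[C@H](OC(C)=O)[C@@H](Cl)C[C@@H]1Cl | intermediate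
25 | (2R,4S,5S,7S,8S)-2-[(S)-1-bromopropyl]-5,7-dichloro-8-[(E)-3-iodoprop-2-enyl]oxocan-4-yl acetate | I/C=C/C[C@@H]1O[C@@H]([C@@H](Br)CC)C[C@H](OC(C)=O)[C@@H](Cl)C[C@@H]1Cl | intermediate
26 | (2R,4S,5S,7S,8S)-2-[(S)-1-bromopropyl]-5,7-dichloro-8-[(E)-pent-2-en-4-ynyl]oxocan-4-yl acetate | C#C/C=C/C[C@@H]1O[C@@H]([C@@H](Br)CC)C[C@H](OC(C)=O)[C@@H](Cl)C[C@@H]1Cl | target

Total step count: 16. Longest linear sequence: 14 (steps 1–4, then 7–16).

Steps most likely to fail

1. Step 14.
- What may go wrong: The ring oxygen is hindered and inductively deactivated, and the oxonium must hold three groups on its concave face. The acetate carbonyl may therefore capture the bromonium first in a 6-exo mode. Chloride may open the acetoxonium at C10 instead of C9. Bromide released from the counter-ion may also compete with chloride.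
- Fallback (known chemistry, from 19 back to 23): The cascade is cut into established operations.
  - Boc2O/DMAP converts 19 into the tert-butyl carbonate F1.
  - BDSB in MeNO2 at −25 °C effects the tethered-carbonate ring-expanding bromoetherification and gives the cis-fused cyclic carbonate F2, with loss of the tert-butyl group.
  - K2CO3/MeOH at 0 °C gives the cis-9,10-diol F3.
  - MeC(OMe)3/PPTS gives the cyclic orthoacetate F4.
  - TMSCl in CH2Cl2 opens F4 to the trans-chloro acetate 23 (orthoester-to-halohydrin-ester opening).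

2. Step 10.
- What may go wrong: The Lewis acid may isomerise the epoxide to a ketone. Opening may occur at the wrong epoxide carbon, or the remote alkene may take part.
- Fallback (from 11 and 9 back to 17): The epoxide is avoided altogether.
  - The antipodal chlorination catalyst converts 11 into the (R)-chloroaldehyde F5.
  - Aldol addition of enolate 13 gives the anti chlorohydrin F6.
  - Evans–Saksena reduction (Me4NBH(OAc)3) gives the 1,3-anti diol F7.
  - Heating in MeOH/H2O lets the C9 hydroxyl displace the C6 chloride directly (5-exo-tet, inversion), giving the 2,3-cis tetrahydrofuranol F8.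
  - Mitsunobu inversion with 4-nitrobenzoic acid, with attack from the open face, gives the ester F9.
  - K2CO3/MeOH removes both the ester and the alkynyl silyl group to give 17.

3. Step 11.
- What may go wrong: Chloride must enter on the face that carries both ring substituents. Substitution may therefore be slow, and elimination to a dihydrofuran may take over at the temperature needed.
- Fallback (from 17 back to 18): Activation and displacement are separated.
  - ClCH2SO2Cl/2,6-lutidine gives the isolable chloromethanesulfonate F10.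
  - LiCl in DMF at or near room temperature displaces it with inversion to give 18.

Further compounds
F1 | step 14 | tert-butyl (1S,3E)-1-[(2S,4S,5S)-4-chloro-5-(prop-2-ynyl)tetrahydrofuran-2-yl]hex-3-enyl carbonate | CC/C=C/C[C@H](OC(=O)OC(C)(C)C)[C@@H]1C[C@H](Cl)[C@H](CC#C)O1
F2 | step 14 | oxocane 9,10-cyclic carbonate (cis-fused; 6S,7S,9R,10S,12R,13S) | CC[C@H](Br)[C@H]1C[C@@H]2OC(=O)O[C@@H]2C[C@H](Cl)[C@H](CC#C)O1
F3 | step 14 | oxocane cis-9,10-diol (6S,7S,9R,10S,12R,13S) | CC[C@H](Br)[C@H]1C[C@H](O)[C@H](O)C[C@H](Cl)[C@H](CC#C)O1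
F4 | step 14 | oxocane 9,10-cyclic methyl orthoacetate (orthoester carbon unassigned) | CC[C@H](Br)[C@H]1C[C@@H]2OC(C)(OC)O[C@@H]2C[C@H](Cl)[C@H](CC#C)O1
F5 | step 10 | (R)-2-chloro-5-(trimethylsilyl)pent-4-ynal | C[Si](C)(C)C#CC[C@@H](Cl)C=O
F6 | step 10 | (4R,5S,8S,10E)-4-chloro-5-hydroxy-8-(4-methoxyphenoxy)-1-(trimethylsilyl)tridec-10-en-1-yn-7-one | CC/C=C/C[C@H](Oc1ccc(OC)cc1)C(=O)C[C@H](O)[C@H](Cl)CC#C[Si](C)(C)C
F7 | step 10 | (4R,5S,7S,8S,10E)-4-chloro-8-(4-methoxyphenoxy)-1-(trimethylsilyl)tridec-10-en-1-yne-5,7-diol | CC/C=C/C[C@H](Oc1ccc(OC)cc1)[C@@H](O)C[C@H](O)[C@H](Cl)CC#C[Si](C)(C)C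
F8 | step 10 | (2S,3S,5S)-5-[(1S,3E)-1-(4-methoxyphenoxy)hex-3-enyl]-2-[3-(trimethylsilyl)prop-2-ynyl]tetrahydrofuran-3-ol | CC/C=C/C[C@H](Oc1ccc(OC)cc1)[C@@H]1C[C@H](O)[C@H](CC#C[Si](C)(C)C)O1
F9 | step 10 | (2S,3R,5S)-5-[(1S,3E)-1-(4-methoxyphenoxy)hex-3-enyl]-2-[3-(trimethylsilyl)prop-2-ynyl]tetrahydrofuran-3-yl 4-nitrobenzoate | CC/C=C/C[C@H](Oc1ccc(OC)cc1)[C@@H]1C[C@@H](OC(=O)c2ccc(cc2)[N+](=O)[O-])[C@H](CC#C[Si](C)(C)C)O1
F10 | step 11 | (2S,3R,5S)-5-[(1S,3E)-1-(4-methoxyphenoxy)hex-3-enyl]-2-(prop-2-ynyl)tetrahydrofuran-3-yl chloromethanesulfonate | CC/C=C/C[C@H](Oc1ccc(OC)cc1)[C@@H]1C[C@@H](OS(=O)(=O)CCl)[C@H](CC#C)O1
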